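## Retrosynthetic overview

1. Target ⇐ protected C20 ketone, by one global base methanolysis that removes three aryl silyl ethers and the C15 benzoate.
2. C5=C6 and C11=C12 (both Z) ⇐ one-pot unsymmetrical double Wittig of a C6–C11 bis-ylide with a C1–C5 keto-aldehyde and a C12–C20 (4S)-4-benzoyloxy-(2E,6Z)-dienal.
3. C15–O, the only stereocentre ⇐ amine-catalysed enantioselective γ-benzoyloxylation of achiral (2E,6Z)-nona-2,6-dienal through its dienamine.
4. C2–C3 ⇐ Mukaiyama–Michael addition of the silyl enol ether of fully silylated phloroacetophenone to acrolein.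
5. No ring is formed: the phloroglucinol ring is bought as 2',4',6'-trihydroxyacetophenone.

Assumption: (Z)-hex-3-ene-1,6-diol is bought as a catalogue compound, and the squaramide aminocatalyst of step 1 (made in two steps from dimethyl squarate, 3,5-bis(trifluoromethyl)aniline and (R)-1-Boc-2-(aminomethyl)pyrrolidine) is a catalyst and not a route step.

Carbon numbers C1–C20 refer to the chain of the target (C1 = ketone carbon, C15 = carbinol carbon). TBS = tert-butyldimethylsilyl.

Catalyst of step 1: 3-{[3,5-bis(trifluoromethyl)phenyl]amino}-4-{[(2R)-pyrrolidin-2-ylmethyl]amino}cyclobut-3-ene-1,2-dione, SMILES O=C1C(=O)C(NC[C@H]2CCCN2)=C1Nc1cc(cc(c1)C(F)(F)F)C(F)(F)F.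

## Route

Step 1
Reactants: 1 (2E,6Z)-nona-2,6-dienal; 2 dibenzoyl peroxide
Product: 3 (2E,4S,6Z)-1-oxonona-2,6-dien-4-yl benzoate
Conditions: (R)-squaramide aminocatalyst named above (20 mol%), hydroquinone (10 mol%), 2 (1.2 equiv, in portions), CH2Cl2, −20 °C, dark, 24–48 h
Reagents that add atoms: none
Why: Proposed new method: the pyrrolidine condenses with 1 to the (1E,3E)-s-trans dienamine with the enamine bond anti to the catalyst arm, the squaramide NH pair on the (2R)-arm hydrogen-bonds a benzoyl carbonyl of 2 and holds the weak O–O bond over the Si face of the remote γ-carbon, so attack of C4 on peroxide oxygen with loss of squaramide-stabilised benzoate gives the 4S benzoate and, after hydrolysis of the conjugated iminium ion, the 2E enal with the isolated 6Z alkene untouched; the closest known reactions are the amine-catalysed enamine α-benzoyloxylation of aldehydes with dibenzoyl peroxide and the hydrogen-bond-directed dienamine γ-functionalisation of enals with nitroalkenes (also the dienamine γ-amination with azodicarboxylates).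

Step 2
Reactants: 4 (Z)-hex-3-ene-1,6-diol
Product: 5 (Z)-1,6-dibromohex-3-ene
Conditions: CBr4 (2.4 equiv), PPh3 (2.5 equiv), CH2Cl2, 0 °C → rt
Reagents that add atoms: carbon tetrabromide, BrC(Br)(Br)Br
Why: Appel reaction, in which each primary alcohol is activated as an alkoxyphosphonium ion and displaced by bromide under neutral conditions that leave the Z-alkene untouched.

Step 3
Reactants: 5 (Z)-1,6-dibromohex-3-ene
Product: 6 [(3Z)-hex-3-ene-1,6-diyl]bis(triphenylphosphonium) dibromide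
Conditions: PPh3 (2.3 equiv), MeCN, reflux, 48 h; precipitation from Et2O, drying in vacuo
Reagents that add atoms: triphenylphosphine, c1ccccc1P(c1ccccc1)c1ccccc1
Why: double SN2 quaternisation of triphenylphosphine by the two primary homoallylic bromides (Wittig salt formation).

Step 4
Reactants: 7 1-(2,4,6-trihydroxyphenyl)ethan-1-one (dried)
Product: 8 tert-butyl{[1-(2,4,6-tris{[tert-butyl(dimethyl)silyl]oxy}phenyl)ethenyl]oxy}dimethylsilane
Conditions: TBSOTf (4.6 equiv), Et3N (7 equiv), CH2Cl2, 0 °C → rt; NaHCO3 work-up; Et3N-deactivated silica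
Reagents that add atoms: tert-butyldimethylsilyl trifluoromethanesulfonate, CC(C)(C)[Si](C)(C)OS(=O)(=O)C(F)(F)F
Why: exhaustive silylation, in which the silyl triflate/amine pair silylates all three phenols and soft-enolises the methyl ketone to its only possible silyl enol ether.

Step 5
Reactants: 8 tert-butyl{[1-(2,4,6-tris{[tert-butyl(dimethyl)silyl]oxy}phenyl)ethenyl]oxy}dimethylsilane; 9 prop-2-enal (acrolein)
Product: 10 5-oxo-5-(2,4,6-tris{[tert-butyl(dimethyl)silyl]oxy}phenyl)pentanal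
Conditions: 5-benzyl-2,2,3-trimethylimidazolidin-4-one·CF3CO2H (MacMillan first-generation imidazolidinone, either enantiomer or racemate, 20 mol%), 9 (3 equiv), CH2Cl2/H2O (20:1), −20 °C
Reagents that add atoms: none
Why: iminium-catalysed Mukaiyama–Michael addition, in which the acrolein iminium ion is attacked at its β-carbon by the unhindered CH2 terminus of the silyl enol ether and water releases the silanol and the aldehyde, giving the 1,5-keto-aldehyde without 1,2-addition and without creating a stereocentre.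

Step 6
Reactants: 6 [(3Z)-hex-3-ene-1,6-diyl]bis(triphenylphosphonium) dibromide; 10 5-oxo-5-(2,4,6-tris{[tert-butyl(dimethyl)silyl]oxy}phenyl)pentanal; 3 (2E,4S,6Z)-1-oxonona-2,6-dien-4-yl benzoate
Product: 13 (3Z,6S,7E,9Z,12Z,15Z)-20-oxo-20-(2,4,6-tris{[tert-butyl(dimethyl)silyl]oxy}phenyl)icosa-3,7,9,12,15-pentaen-6-yl benzoate, via bis-ylide 11 (not isolated), via mono-olefinated ylide 12 (not isolated)
Conditions: 6 (1.5 equiv), NaN(SiMe3)2 (3.0 equiv), THF, −78 → 0 °C, 30 min; 10 (1.0 equiv) dropwise at −100 °C, then → −30 °C; 3 (2.2 equiv) at −100 °C → rt; excess 3 recovered by chromatography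
Reagents that add atoms: none
Why: one-pot unsymmetrical double Wittig olefination of a non-stabilised bis-ylide under lithium-free conditions, where kinetic cis-oxaphosphetane formation gives the new C5=C6 and C11=C12 Z-alkenes, the di-ortho-silyloxy aryl ketone is too hindered and electron-rich to react, and the benzoate and the C15 centre survive because the enal is consumed at low temperature faster than ester attack or γ-deprotonation.

Step 7
Reactants: 13 (3Z,6S,7E,9Z,12Z,15Z)-20-oxo-20-(2,4,6-tris{[tert-butyl(dimethyl)silyl]oxy}phenyl)icosa-3,7,9,12,15-pentaen-6-yl benzoate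
Product: 14 (5Z,8Z,11Z,13E,15S,17Z)-15-hydroxy-1-(2,4,6-trihydroxyphenyl)icosa-5,8,11,13,17-pentaen-1-one
Conditions: K2CO3 (6 equiv), degassed MeOH/THF (4:1), 0 °C → rt, dark, argon; then pH 6 phosphate buffer, EtOAc extraction
Reagents that add atoms: none
Why: base-mediated methanolysis (transesterification), in which methoxide cleaves the three phenolic silyl ethers and the benzoate by acyl–oxygen cleavage, so the C15–O bond, its S configuration and the polyene geometry are untouched.

## Compound list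

1 | (2E,6Z)-nona-2,6-dienal | CC/C=C\CC/C=C/C=O | starting material
2 | dibenzoyl peroxide | O=C(OOC(=O)c1ccccc1)c1ccccc1 | starting material
3 | (2E,4S,6Z)-1-oxonona-2,6-dien-4-yl benzoate | CC/C=C\C[C@H](OC(=O)c1ccccc1)/C=C/C=O | intermediate
4 | (Z)-hex-3-ene-1,6-diol | OCC/C=C\CCO | starting material
5 | (Z)-1,6-dibromohex-3-ene | BrCC/C=C\CCBr | intermediate
6 | [(3Z)-hex-3-ene-1,6-diyl]bis(triphenylphosphonium) dibromide | [Br-].[Br-].c1ccccc1[P+](c1ccccc1)(c1ccccc1)CC/C=C\CC[P+](c1ccccc1)(c1ccccc1)c1ccccc1 | intermediate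
7 | 1-(2,4,6-trihydroxyphenyl)ethan-1-one | CC(=O)c1c(O)cc(O)cc1O | starting material
8 | tert-butyl{[1-(2,4,6-tris{[tert-butyl(dimethyl)silyl]oxy}phenyl)ethenyl]oxy}dimethylsilane | C=C(O[Si](C)(C)C(C)(C)C)c1c(O[Si](C)(C)C(C)(C)C)cc(O[Si](C)(C)C(C)(C)C)cc1O[Si](C)(C)C(C)(C)C | intermediate
9 | prop-2-enal (acrolein) | C=CC=O | starting material
10 | 5-oxo-5-(2,4,6-tris{[tert-butyl(dimethyl)silyl]oxy}phenyl)pentanal | O=CCCCC(=O)c1c(O[Si](C)(C)C(C)(C)C)cc(O[Si](C)(C)C(C)(C)C)cc1O[Si](C)(C)C(C)(C)C | intermediate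
11 | (3Z)-hex-3-ene-1,6-diylidenebis(triphenylphosphorane) (bis-ylide) | c1ccccc1P(c1ccccc1)(c1ccccc1)=CC/C=C\CC=P(c1ccccc1)(c1ccccc1)c1ccccc1 | intermediate (not isolated)
12 | {(3Z,6Z)-11-oxo-11-(2,4,6-tris{[tert-butyl(dimethyl)silyl]oxy}phenyl)undeca-3,6-dien-1-ylidene}triphenylphosphorane (mono-olefinated ylide) | O=C(CCC/C=C\C/C=C\CC=P(c1ccccc1)(c1ccccc1)c1ccccc1)c1c(O[Si](C)(C)C(C)(C)C)cc(O[Si](C)(C)C(C)(C)C)cc1O[Si](C)(C)C(C)(C)C | intermediate (not isolated)
13 | (3Z,6S,7E,9Z,12Z,15Z)-20-oxo-20-(2,4,6-tris{[tert-butyl(dimethyl)silyl]oxy}phenyl)icosa-3,7,9,12,15-pentaen-6-yl benzoate | CC/C=C\C[C@H](OC(=O)c1ccccc1)/C=C/C=C\C/C=C\C/C=C\CCCC(=O)c1c(O[Si](C)(C)C(C)(C)C)cc(O[Si](C)(C)C(C)(C)C)cc1O[Si](C)(C)C(C)(C)C | intermediate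
14 | (5Z,8Z,11Z,13E,15S,17Z)-15-hydroxy-1-(2,4,6-trihydroxyphenyl)icosa-5,8,11,13,17-pentaen-1-one | CC/C=C\C[C@H](O)/C=C/C=C\C/C=C\C/C=C\CCCC(=O)c1c(O)cc(O)cc1O | target

## Step count and risks

Total steps: 7. Longest linear sequence: 4 steps (7 → 8 → 10 → 13 → 14, or 4 → 5 → 6 → 13 → 14).

**Step 1 (the proposed new step).** It may fail through α- instead of γ-attack, through N-benzoyloxylation of the catalyst by 2, or through low enantioselectivity. The sense of induction is predicted from a model, not measured; a 3Z-dienamine or the syn rotamer would erode or reverse it. The product could also racemise by re-forming the dienamine. Enantiomeric excess and sense are checked by chiral HPLC against the sample from the fallback; if the sense is reversed, the (S)-catalyst is used.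

The fallback uses known chemistry, sets out from 2 and comes back to the route at 3. Purchased achiral (Z)-hept-4-enal F1 is α-benzoyloxylated with 2 under (S)-2-(triphenylmethyl)pyrrolidine catalysis (10 mol%, hydroquinone 10 mol%, THF, 0 °C). This is steric-shielding enamine catalysis, with oxygen delivered to the enamine face away from the trityl group, and gives (2S,4Z)-1-oxohept-4-en-2-yl benzoate F2. Crude F2 is treated with (triphenylphosphoranylidene)acetaldehyde (1.05 equiv, toluene, rt) in an E-selective Wittig reaction that gives 3. This costs one extra step.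

**Step 5.** The silyl enol ether 8 may protodesilylate under the aqueous ammonium salt, acrolein may polymerise, and the addition may be slow.

The fallback sets out from 7 and comes back at 10. Compound 7 is silylated (TBSCl, imidazole, DMF, 40 °C) to 1-(2,4,6-tris{[tert-butyl(dimethyl)silyl]oxy}phenyl)ethan-1-one F3. Its lithium enolate (LiN(SiMe3)2, THF, −78 °C) is alkylated with allyl bromide to 1-(2,4,6-tris{[tert-butyl(dimethyl)silyl]oxy}phenyl)pent-4-en-1-one F4. Anti-Markovnikov hydroboration–oxidation (9-BBN, THF; then NaBO3·4H2O) gives 5-hydroxy-1-(2,4,6-tris{[tert-butyl(dimethyl)silyl]oxy}phenyl)pentan-1-one F5. Dess–Martin periodinane (NaHCO3, CH2Cl2) then gives 10.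

**Step 6.** The one-pot sequence is statistical, so symmetrical bis-adducts form. Z/E control at C11=C12 may be incomplete, and the ylide may attack the benzoate or deprotonate 3.

The fallback builds the triene stepwise; it sets out from 4 and 10 and comes back at 12. Mono-bromination of 4 (48% aqueous HBr, toluene, reflux) gives (Z)-6-bromohex-3-en-1-ol F6. PPh3 in MeCN at reflux gives [(3Z)-6-hydroxyhex-3-en-1-yl]triphenylphosphonium bromide F7. Its oxido-ylide (NaN(SiMe3)2, 2 equiv, THF, −78 °C) reacts with 10 to give (5Z,8Z)-11-hydroxy-1-(2,4,6-tris{[tert-butyl(dimethyl)silyl]oxy}phenyl)undeca-5,8-dien-1-one F8. Appel bromination (CBr4, PPh3, CH2Cl2, 0 °C) gives (5Z,8Z)-11-bromo-1-(2,4,6-tris{[tert-butyl(dimethyl)silyl]oxy}phenyl)undeca-5,8-dien-1-one F9. PPh3 in MeCN at 70 °C gives [(3Z,6Z)-11-oxo-11-(2,4,6-tris{[tert-butyl(dimethyl)silyl]oxy}phenyl)undeca-3,6-dien-1-yl]triphenylphosphonium bromide F10. NaN(SiMe3)2 (1.0 equiv, THF, −78 °C) converts F10 into 12, which reacts with only 1.0 equiv of 3 (−100 °C → rt) to give 13.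

## Further compounds

F1 | step 1 | (Z)-hept-4-enal (purchased, achiral) | CC/C=C\CCC=O
F2 | step 1 | (2S,4Z)-1-oxohept-4-en-2-yl benzoate | CC/C=C\C[C@H](OC(=O)c1ccccc1)C=O
F3 | step 5 | 1-(2,4,6-tris{[tert-butyl(dimethyl)silyl]oxy}phenyl)ethan-1-one | CC(=O)c1c(O[Si](C)(C)C(C)(C)C)cc(O[Si](C)(C)C(C)(C)C)cc1O[Si](C)(C)C(C)(C)C
F4 | step 5 | 1-(2,4,6-tris{[tert-butyl(dimethyl)silyl]oxy}phenyl)pent-4-en-1-one | C=CCCC(=O)c1c(O[Si](C)(C)C(C)(C)C)cc(O[Si](C)(C)C(C)(C)C)cc1O[Si](C)(C)C(C)(C)C
F5 | step 5 | 5-hydroxy-1-(2,4,6-tris{[tert-butyl(dimethyl)silyl]oxy}phenyl)pentan-1-one | OCCCCC(=O)c1c(O[Si](C)(C)C(C)(C)C)cc(O[Si](C)(C)C(C)(C)C)cc1O[Si](C)(C)C(C)(C)C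
F6 | step 6 | (Z)-6-bromohex-3-en-1-ol | OCC/C=C\CCBr
F7 | step 6 | [(3Z)-6-hydroxyhex-3-en-1-yl]triphenylphosphonium bromide | [Br-].OCC/C=C\CC[P+](c1ccccc1)(c1ccccc1)c1ccccc1
F8 | step 6 | (5Z,8Z)-11-hydroxy-1-(2,4,6-tris{[tert-butyl(dimethyl)silyl]oxy}phenyl)undeca-5,8-dien-1-one | OCC/C=C\C/C=C\CCCC(=O)c1c(O[Si](C)(C)C(C)(C)C)cc(O[Si](C)(C)C(C)(C)C)cc1O[Si](C)(C)C(C)(C)C
F9 | step 6 | (5Z,8Z)-11-bromo-1-(2,4,6-tris{[tert-butyl(dimethyl)silyl]oxy}phenyl)undeca-5,8-dien-1-one | BrCC/C=C\C/C=C\CCCC(=O)c1c(O[Si](C)(C)C(C)(C)C)cc(O[Si](C)(C)C(C)(C)C)cc1O[Si](C)(C)C(C)(C)C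
F10 | step 6 | [(3Z,6Z)-11-oxo-11-(2,4,6-tris{[tert-butyl(dimethyl)silyl]oxy}phenyl)undeca-3,6-dien-1-yl]triphenylphosphonium bromide | [Br-].O=C(CCC/C=C\C/C=C\CC[P+](c1ccccc1)(c1ccccc1)c1ccccc1)c1c(O[Si](C)(C)C(C)(C)C)cc(O[Si](C)(C)C(C)(C)C)cc1O[Si](C)(C)C(C)(C)C
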